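## Retrosynthetic overview

1. The target comes from regioselective hydrolysis of a 2,5-dimethoxy-para-quinone, itself from oxidative demethylation of a 1,2,4,5-tetramethoxyarene; the quinone ring is a purchased benzene ring unveiled last.
2. The arene–side-chain bond and the (E)-trisubstituted alkene come from zirconium-catalysed methylalumination of a terminal alkyne and palladium-catalysed coupling of the alkenylalane with 2,3,5,6-tetramethoxybenzyl chloride.
3. The alkyne comes from one-carbon homologation of a propargyl group, the exocyclic methylene from ketone methylenation, and the propargyl ketone from Eschenmoser–Tanabe fragmentation of a bicyclic epoxy ketone.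
4. That bicyclic cyclopentenone (Wacker oxidation, then aldol condensation of an allyl ketone) exists only to equilibrate the secondary methyl trans to the angular methyl; the quaternary centre comes from ketoreductase desymmetrisation of achiral 2-allyl-2-methylcyclohexane-1,3-dione, then deoxygenation.
5. Ring order: the cyclohexane ring is present from the start; a temporary cyclopentenone ring is annulated and cleaved again; no other ring is built.

Assumption: 1,2,4,5-tetramethoxybenzene and a ketoreductase screening panel are purchased; simple reagents (allyl methyl carbonate, MeI, DMF and the like) are named under the steps and not numbered.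

## Route

Step 1
Reactants: 1 2-methylcyclohexane-1,3-dione
Product: 2 2-methyl-2-(prop-2-en-1-yl)cyclohexane-1,3-dione
Conditions: allyl methyl carbonate (1.2 equiv), Pd(PPh3)4 (2 mol %), THF, 25–40 °C
Reagents that add atoms: allyl methyl carbonate, C=CCOC(=O)OC
Why: Tsuji–Trost allylation under neutral conditions, in which zerovalent palladium ionises the carbonate, the released methoxide deprotonates the acidic dione, and any O-allyl enol ether re-ionises, so irreversible C-allylation gives the achiral, prochiral dione.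

Step 2
Reactants: 2 2-methyl-2-(prop-2-en-1-yl)cyclohexane-1,3-dione
Product: 3 (2S,3S)-3-hydroxy-2-methyl-2-(prop-2-en-1-yl)cyclohexan-1-one
Conditions: ketoreductase (NADPH-dependent, screened for the (2S,3S) product), NADP+ (cat.), i-PrOH (10 vol %), potassium phosphate buffer pH 7, 30 °C
Reagents that add atoms: none
Why: Enzymatic desymmetrisation, in which the ketoreductase as chiral catalyst reduces one of the two enantiotopic carbonyl groups from one face only, so the quaternary C2 and the carbinol C3 are set together in high ee with hydride recycled from isopropanol.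

Step 3
Reactants: 3 (2S,3S)-3-hydroxy-2-methyl-2-(prop-2-en-1-yl)cyclohexan-1-one
Product: 4 O-[(1S,2S)-2-methyl-3-oxo-2-(prop-2-en-1-yl)cyclohexyl] O-phenyl carbonothioate
Conditions: PhOC(S)Cl, pyridine, DMAP (cat.), CH2Cl2, 0 → 25 °C
Reagents that add atoms: O-phenyl carbonochloridothioate, S=C(Cl)Oc1ccccc1
Why: O-Thioacylation of the secondary alcohol installs the radical leaving group for a Barton–McCombie deoxygenation under non-basic conditions that cannot trigger retro-aldol cleavage and touch no stereocentre.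

Step 4
Reactants: 4 O-[(1S,2S)-2-methyl-3-oxo-2-(prop-2-en-1-yl)cyclohexyl] O-phenyl carbonothioate
Product: 5 (2R)-2-methyl-2-(prop-2-en-1-yl)cyclohexan-1-one
Conditions: Bu3SnH (2 equiv, 0.3 M), AIBN (cat.), toluene, 100 °C
Reagents that add atoms: none
Why: Barton–McCombie radical deoxygenation, in which the stannyl radical adds to C=S, the C–O bond fragments and the ring radical is reduced by concentrated Bu3SnH faster than any 1,2-acyl shift, removing the superfluous carbinol centre and leaving the quaternary centre intact.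

Step 5
Reactants: 5 (2R)-2-methyl-2-(prop-2-en-1-yl)cyclohexan-1-one
Product: 7 (2R,6RS)-2,6-dimethyl-2-(prop-2-en-1-yl)cyclohexan-1-one (mixture of C6 epimers), via lithium enolate 6 (not isolated)
Conditions: LiN(i-Pr)2, THF, −78 °C; then MeI, −78 → 0 °C
Reagents that add atoms: iodomethane, CI
Why: Kinetic enolate alkylation, regiospecific because only C6 carries alpha hydrogens, with the new C6 centre deliberately left uncontrolled since it is corrected in step 7.

Step 6
Reactants: 7 (2R,6RS)-2,6-dimethyl-2-(prop-2-en-1-yl)cyclohexan-1-one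
Product: 8 (2R,6RS)-2,6-dimethyl-2-(2-oxopropyl)cyclohexan-1-one
Conditions: PdCl2 (10 mol %), CuCl (1 equiv), O2 (1 atm), DMF/H2O 7:1, 25 °C
Reagents that add atoms: water, O
Why: Tsuji–Wacker oxidation, in which divalent palladium activates the terminal alkene for Markovnikov attack of water and CuCl/O2 reoxidise the palladium, giving the methyl ketone of a 1,4-diketone without affecting either stereocentre.

Step 7
Reactants: 8 (2R,6RS)-2,6-dimethyl-2-(2-oxopropyl)cyclohexan-1-one
Product: 10 (4R,7aR)-4,7a-dimethyl-1,4,5,6,7,7a-hexahydro-2H-inden-2-one, via aldol adduct 9 (not isolated)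
Conditions: KOH, xylenes, 110 °C (Dean–Stark); then NaOMe (0.2 equiv), MeOH, 65 °C
Reagents that add atoms: none
Why: Intramolecular aldol condensation closes the cyclopentenone, and because the C4 hydrogen is gamma to the enone it epimerises through the dienolate to the isomer with the C4 methyl equatorial and trans to the axial angular methyl (the cis isomer has a 1,3-diaxial methyl/methyl clash), so this centre is set under thermodynamic control relative to the enzyme-derived quaternary centre.

Step 8
Reactants: 10 (4R,7aR)-4,7a-dimethyl-1,4,5,6,7,7a-hexahydro-2H-inden-2-one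
Product: 11 (4R,7aR)-3,3a-epoxy-4,7a-dimethyloctahydro-2H-inden-2-one (oxirane face inconsequential)
Conditions: 30% H2O2, aq NaOH, MeOH, 0 → 25 °C
Reagents that add atoms: hydrogen peroxide, OO
Why: Weitz–Scheffer nucleophilic epoxidation by conjugate addition of hydroperoxide and ring closure of the enolate, where the oxirane configuration does not matter because both carbons lose it in step 9 and C4 stops being acidic once the enone is consumed.

Step 9
Reactants: 11 (4R,7aR)-3,3a-epoxy-4,7a-dimethyloctahydro-2H-inden-2-one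
Product: 13 (2R,6R)-2,6-dimethyl-2-(prop-2-yn-1-yl)cyclohexan-1-one, via tosylhydrazone 12 (not isolated)
Conditions: TsNHNH2 (1.1 equiv), AcOH/CH2Cl2 1:1, −20 → 25 °C
Reagents that add atoms: none
Why: Eschenmoser–Tanabe fragmentation of the alpha,beta-epoxy tosylhydrazone cleaves the C3–C3a bond with loss of N2 and sulfinate to give the ring ketone and a terminal alkyne, under cold, weakly acidic conditions that do not enolise the hindered ketone, so both stereocentres are kept.

Step 10
Reactants: 13 (2R,6R)-2,6-dimethyl-2-(prop-2-yn-1-yl)cyclohexan-1-one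
Product: 14 (1R,3R)-1,3-dimethyl-2-methylidene-1-(prop-2-yn-1-yl)cyclohexane
Conditions: Zn, CH2Br2, TiCl4 (reagent pre-formed in THF at 5 °C), CH2Cl2, 0 → 25 °C
Reagents that add atoms: dibromomethane, BrCBr
Why: Takai–Lombardo methylenation with a non-basic zinc/titanium methylene reagent converts hindered, enolisable ketones to methylene compounds without epimerising the alpha stereocentre and leaves the terminal alkyne alone.

Step 11
Reactants: 14 (1R,3R)-1,3-dimethyl-2-methylidene-1-(prop-2-yn-1-yl)cyclohexane
Product: 16 3-[(1R,3R)-1,3-dimethyl-2-methylidenecyclohexyl]propanal, via alkenylborane 15 (not isolated)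
Conditions: (c-C6H11)2BH (from BH3·SMe2 and cyclohexene), THF, 0 → 25 °C; then 30% H2O2, pH 8 phosphate buffer, 0 → 25 °C
Reagents that add atoms: hydrogen peroxide, OO
Why: Anti-Markovnikov hydroboration–oxidation, in which the bulky dialkylborane adds once to the terminal alkyne and not to the hindered 1,1-disubstituted alkene, and oxidation of the alkenylborane gives the aldehyde through its enol.

Step 12
Reactants: 16 3-[(1R,3R)-1,3-dimethyl-2-methylidenecyclohexyl]propanal
Product: 17 (1R,3R)-1-(but-3-yn-1-yl)-1,3-dimethyl-2-methylidenecyclohexane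
Conditions: dimethyl (1-diazo-2-oxopropyl)phosphonate, K2CO3, MeOH, 0 → 25 °C
Reagents that add atoms: dimethyl (1-diazo-2-oxopropyl)phosphonate, COP(=O)(OC)C(=[N+]=[N-])C(C)=O
Why: Seyferth–Gilbert homologation in the Ohira–Bestmann variant, in which the diazomethylphosphonate anion olefinates the aldehyde and loss of N2 with 1,2-hydrogen shift gives the one-carbon-longer terminal alkyne under base too mild to affect any stereocentre.

Step 13
Reactants: 18 1,2,4,5-tetramethoxybenzene
Product: 20 2,3,5,6-tetramethoxybenzaldehyde, via aryllithium 19 (not isolated)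
Conditions: n-BuLi, THF, 0 → 25 °C; then DMF, 0 °C; aqueous work-up
Reagents that add atoms: N,N-dimethylformamide, CN(C)C=O
Why: Directed ortho-lithiation of the ring hydrogen flanked by two methoxy groups followed by formylation of the aryllithium with DMF.

Step 14
Reactants: 20 2,3,5,6-tetramethoxybenzaldehyde
Product: 21 (2,3,5,6-tetramethoxyphenyl)methanol
Conditions: NaBH4, MeOH, 0 °C
Reagents that add atoms: none
Why: Simple hydride reduction of the aldehyde to the benzylic alcohol.

Step 15
Reactants: 21 (2,3,5,6-tetramethoxyphenyl)methanol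
Product: 22 3-(chloromethyl)-1,2,4,5-tetramethoxybenzene
Conditions: SOCl2, CH2Cl2, 0 → 25 °C; used directly
Reagents that add atoms: thionyl chloride, ClS(Cl)=O
Why: Chlorodehydroxylation of the electron-rich benzylic alcohol through its chlorosulfite.

Step 16
Reactants: 17 (1R,3R)-1-(but-3-yn-1-yl)-1,3-dimethyl-2-methylidenecyclohexane; 22 3-(chloromethyl)-1,2,4,5-tetramethoxybenzene
Product: 24 3-{(2E)-5-[(1R,3R)-1,3-dimethyl-2-methylidenecyclohexyl]-3-methylpent-2-en-1-yl}-1,2,4,5-tetramethoxybenzene, via alkenylalane 23 (not isolated)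
Conditions: Me3Al (2 equiv), Cp2ZrCl2 (0.25 equiv), CH2Cl2, 0 → 25 °C; evaporate; then 22, Pd(PPh3)4 (5 mol %), THF, 25 °C
Reagents that add atoms: trimethylaluminium, C[Al](C)C
Why: Negishi zirconium-catalysed methylalumination adds Me and Al syn across the terminal alkyne (Al on the terminal carbon), fixing the (E)-trisubstituted alkene, and zerovalent-palladium-catalysed cross-coupling of the alkenylalane with the benzylic chloride proceeds with retention of geometry while the hindered exocyclic alkene does not carbometalate.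

Step 17
Reactants: 24 3-{(2E)-5-[(1R,3R)-1,3-dimethyl-2-methylidenecyclohexyl]-3-methylpent-2-en-1-yl}-1,2,4,5-tetramethoxybenzene
Product: 25 3-{(2E)-5-[(1R,3R)-1,3-dimethyl-2-methylidenecyclohexyl]-3-methylpent-2-en-1-yl}-2,5-dimethoxycyclohexa-2,5-diene-1,4-dione
Conditions: (NH4)2Ce(NO3)6 (2.5 equiv), MeCN/H2O 2:1, 0 °C
Reagents that add atoms: water, O
Why: Oxidative demethylation, in which tetravalent cerium oxidises the electron-rich arene to its radical cation, water adds at two para methoxy-bearing carbons and methanol is lost to give the para-quinone, the isolated alkenes being inert at 0 °C.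

Step 18
Reactants: 25 3-{(2E)-5-[(1R,3R)-1,3-dimethyl-2-methylidenecyclohexyl]-3-methylpent-2-en-1-yl}-2,5-dimethoxycyclohexa-2,5-diene-1,4-dione
Product: 27 metachromin A [2-hydroxy-5-methoxy-3-{(2E)-5-[(1R,3R)-1,3-dimethyl-2-methylidenecyclohexyl]-3-methylpent-2-en-1-yl}cyclohexa-2,5-diene-1,4-dione], via potassium salt 26 (not isolated)
Conditions: 2 M aq KOH, MeOH, 25 °C; then 1 M HCl
Reagents that add atoms: potassium hydroxide, [K+].[OH-]
Why: Addition–elimination on a vinylogous ester, in which hydroxide attacks the methoxy-bearing carbon next to the side chain because that methoxy group is twisted out of conjugation and is the more electrophilic, the quinonolate formed resists further attack until acidification, and any ortho-quinone regioisomer from step 17 converges on the same product.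

## Compound list

1 | 2-methylcyclohexane-1,3-dione | CC1C(=O)CCCC1=O | starting material
2 | 2-methyl-2-(prop-2-en-1-yl)cyclohexane-1,3-dione | C=CCC1(C)C(=O)CCCC1=O | intermediate
3 | (2S,3S)-3-hydroxy-2-methyl-2-(prop-2-en-1-yl)cyclohexan-1-one | O=C1CCC[C@H](O)[C@]1(C)CC=C | intermediate
4 | O-[(1S,2S)-2-methyl-3-oxo-2-(prop-2-en-1-yl)cyclohexyl] O-phenyl carbonothioate | O=C1CCC[C@H](OC(=S)Oc2ccccc2)[C@]1(C)CC=C | intermediate
5 | (2R)-2-methyl-2-(prop-2-en-1-yl)cyclohexan-1-one | O=C1CCCC[C@]1(C)CC=C | intermediate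
6 | lithium (6R)-6-methyl-6-(prop-2-en-1-yl)cyclohex-1-en-1-olate | [Li]OC1=CCCC[C@]1(C)CC=C | intermediate (not isolated)
7 | (2R,6RS)-2,6-dimethyl-2-(prop-2-en-1-yl)cyclohexan-1-one | O=C1C(C)CCC[C@]1(C)CC=C | intermediate
8 | (2R,6RS)-2,6-dimethyl-2-(2-oxopropyl)cyclohexan-1-one | O=C1C(C)CCC[C@]1(C)CC(C)=O | intermediate
9 | (7aR)-3a-hydroxy-4,7a-dimethyloctahydro-2H-inden-2-one | O=C1CC2(O)C(C)CCC[C@]2(C)C1 | intermediate (not isolated)
10 | (4R,7aR)-4,7a-dimethyl-1,4,5,6,7,7a-hexahydro-2H-inden-2-one | O=C1C=C2[C@H](C)CCC[C@]2(C)C1 | intermediate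
11 | (4R,7aR)-3,3a-epoxy-4,7a-dimethyloctahydro-2H-inden-2-one | O=C1C2OC23[C@H](C)CCC[C@]3(C)C1 | intermediate
12 | N'-[(4R,7aR)-3,3a-epoxy-4,7a-dimethyloctahydro-2H-inden-2-ylidene]-4-methylbenzenesulfonohydrazide | Cc1ccc(cc1)S(=O)(=O)NN=C1C2OC23[C@H](C)CCC[C@]3(C)C1 | intermediate (not isolated)
13 | (2R,6R)-2,6-dimethyl-2-(prop-2-yn-1-yl)cyclohexan-1-one | O=C1[C@H](C)CCC[C@]1(C)CC#C | intermediate
14 | (1R,3R)-1,3-dimethyl-2-methylidene-1-(prop-2-yn-1-yl)cyclohexane | C=C1[C@H](C)CCC[C@]1(C)CC#C | intermediate
15 | dicyclohexyl{(1E)-3-[(1R,3R)-1,3-dimethyl-2-methylidenecyclohexyl]prop-1-en-1-yl}borane | C=C1[C@H](C)CCC[C@]1(C)C/C=C/B(C2CCCCC2)C2CCCCC2 | intermediate (not isolated)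
16 | 3-[(1R,3R)-1,3-dimethyl-2-methylidenecyclohexyl]propanal | C=C1[C@H](C)CCC[C@]1(C)CCC=O | intermediate
17 | (1R,3R)-1-(but-3-yn-1-yl)-1,3-dimethyl-2-methylidenecyclohexane | C=C1[C@H](C)CCC[C@]1(C)CCC#C | intermediate
18 | 1,2,4,5-tetramethoxybenzene | COc1cc(OC)c(OC)cc1OC | starting material
19 | (2,3,5,6-tetramethoxyphenyl)lithium | [Li]c1c(OC)c(OC)cc(OC)c1OC | intermediate (not isolated)
20 | 2,3,5,6-tetramethoxybenzaldehyde | O=Cc1c(OC)c(OC)cc(OC)c1OC | intermediate
21 | (2,3,5,6-tetramethoxyphenyl)methanol | OCc1c(OC)c(OC)cc(OC)c1OC | intermediate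
22 | 3-(chloromethyl)-1,2,4,5-tetramethoxybenzene | ClCc1c(OC)c(OC)cc(OC)c1OC | intermediate
23 | {(1E)-4-[(1R,3R)-1,3-dimethyl-2-methylidenecyclohexyl]-2-methylbut-1-en-1-yl}dimethylalumane | C=C1[C@H](C)CCC[C@]1(C)CC/C(C)=C/[Al](C)C | intermediate (not isolated)
24 | 3-{(2E)-5-[(1R,3R)-1,3-dimethyl-2-methylidenecyclohexyl]-3-methylpent-2-en-1-yl}-1,2,4,5-tetramethoxybenzene | C=C1[C@H](C)CCC[C@]1(C)CC/C(C)=C/Cc1c(OC)c(OC)cc(OC)c1OC | intermediate
25 | 3-{(2E)-5-[(1R,3R)-1,3-dimethyl-2-methylidenecyclohexyl]-3-methylpent-2-en-1-yl}-2,5-dimethoxycyclohexa-2,5-diene-1,4-dione | C=C1[C@H](C)CCC[C@]1(C)CC/C(C)=C/CC1=C(OC)C(=O)C=C(OC)C1=O | intermediate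
26 | potassium 2-{(2E)-5-[(1R,3R)-1,3-dimethyl-2-methylidenecyclohexyl]-3-methylpent-2-en-1-yl}-4-methoxy-3,6-dioxocyclohexa-1,4-dien-1-olate | C=C1[C@H](C)CCC[C@]1(C)CC/C(C)=C/CC1=C([O-])C(=O)C=C(OC)C1=O.[K+] | intermediate (not isolated)
27 | metachromin A, 2-hydroxy-5-methoxy-3-{(2E)-5-[(1R,3R)-1,3-dimethyl-2-methylidenecyclohexyl]-3-methylpent-2-en-1-yl}cyclohexa-2,5-diene-1,4-dione | C=C1[C@H](C)CCC[C@]1(C)CC/C(C)=C/CC1=C(O)C(=O)C=C(OC)C1=O | target

## Step count and risks

Total step count: 18 (15 in the terpenoid line, 3 for the arene).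
Longest linear sequence: 15 steps (steps 1–12, then 16–18).

Three steps most likely to fail:

Step 9, the Eschenmoser–Tanabe fragmentation (together with the epoxidation of the hindered enone that feeds it). The fallback degrades the enone oxidatively instead of fragmenting it; it sets out from 10 and comes back at 17. Ozonolysis of 10 with oxidative work-up (O3, CH2Cl2/MeOH, −78 °C; then H2O2, HCO2H) cleaves the enone with loss of C3 and gives 2-[(1R,3R)-1,3-dimethyl-2-oxocyclohexyl]acetic acid F1. Me3SiCHN2 in MeOH/toluene gives methyl 2-[(1R,3R)-1,3-dimethyl-2-oxocyclohexyl]acetate F2. Methylenation with Zn, CH2Br2 and TiCl4 gives methyl 2-[(1R,3R)-1,3-dimethyl-2-methylidenecyclohexyl]acetate F3. LiAlH4 in Et2O gives 2-[(1R,3R)-1,3-dimethyl-2-methylidenecyclohexyl]ethan-1-ol F4. I2, PPh3 and imidazole give (1R,3R)-1-(2-iodoethyl)-1,3-dimethyl-2-methylidenecyclohexane F5. Displacement with LiC≡CH·H2NCH2CH2NH2 in DMSO then gives 17, bypassing steps 8–12.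

Step 10, methylenation of the hindered, epimerisable ketone. The fallback replaces direct methylenation by a two-stage Peterson olefination; it sets out from 13 and comes back at 14. Inverse addition of 13 to excess Me3SiCH2Li/CeCl3 (THF, −78 °C) gives (2R,6R)-2,6-dimethyl-2-(prop-2-yn-1-yl)-1-[(trimethylsilyl)methyl]cyclohexan-1-ol F6. KH in THF then induces syn-elimination of the silanolate to give 14.

Step 16, the one-pot methylalumination and benzylic cross-coupling. The fallback reverses the polarity of the coupling; it sets out from 17 and comes back at 24. Alkenylalane 23 is quenched with I2 (THF, −30 °C) to give (1R,3R)-1-[(3E)-4-iodo-3-methylbut-3-en-1-yl]-1,3-dimethyl-2-methylidenecyclohexane F7. Chloride 22 is converted with Zn dust and LiCl in THF into chlorido[(2,3,5,6-tetramethoxyphenyl)methyl]zinc F8. Negishi coupling of F7 with F8 under Pd(PPh3)4 (zerovalent palladium) gives 24.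

## Further compounds

F1 | step 9 | 2-[(1R,3R)-1,3-dimethyl-2-oxocyclohexyl]acetic acid | O=C1[C@H](C)CCC[C@]1(C)CC(=O)O
F2 | step 9 | methyl 2-[(1R,3R)-1,3-dimethyl-2-oxocyclohexyl]acetate | O=C1[C@H](C)CCC[C@]1(C)CC(=O)OC
F3 | step 9 | methyl 2-[(1R,3R)-1,3-dimethyl-2-methylidenecyclohexyl]acetate | C=C1[C@H](C)CCC[C@]1(C)CC(=O)OC
F4 | step 9 | 2-[(1R,3R)-1,3-dimethyl-2-methylidenecyclohexyl]ethan-1-ol | C=C1[C@H](C)CCC[C@]1(C)CCO
F5 | step 9 | (1R,3R)-1-(2-iodoethyl)-1,3-dimethyl-2-methylidenecyclohexane | C=C1[C@H](C)CCC[C@]1(C)CCI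
F6 | step 10 | (2R,6R)-2,6-dimethyl-2-(prop-2-yn-1-yl)-1-[(trimethylsilyl)methyl]cyclohexan-1-ol | C[Si](C)(C)CC1(O)[C@H](C)CCC[C@]1(C)CC#C
F7 | step 16 | (1R,3R)-1-[(3E)-4-iodo-3-methylbut-3-en-1-yl]-1,3-dimethyl-2-methylidenecyclohexane | C=C1[C@H](C)CCC[C@]1(C)CC/C(C)=C/I
F8 | step 16 | chlorido[(2,3,5,6-tetramethoxyphenyl)methyl]zinc | Cl[Zn]Cc1c(OC)c(OC)cc(OC)c1OC
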